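Per unit of free catalyst charged, the midnight flask carries 1.10 units of impurity, and its product climbs for days and then lies flat.

all flasks: free catalyst 0.20 mM; impurity 0.22 mM
- midnight: substrate 0.10 M; partner 0.20 M; the very flask that is asked about, followed so far
- dawn: substrate 0.15 M; partner 0.20 M; run made earlier
- flask: substrate 0.10 M; partner 0.200 M; time 8.0 d

| midnight: time / h | midnight: product / % | dawn: time / h | dawn: product / % |
|---|---|---|---|
| 8.00 | 9.8 | 3.00 | 4.0 |
| 25.0 | 14.2 | 5.00 | 5.3 |
| 40.0 | 14.7 | 8.00 | 8.2 |
| 72.0 | 15.5 | 12.0 | 9.0 |
| 96.0 | 16.4 | 15.0 | 10.3 |
| 120 | 16.5 | 25.0 | 12.4 |
| 144 | 15.9 | 40.0 | 13.3 |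

(standard deviation of a reading: 0.3 percentage points)

- product taken out counts as made
- additions bring no volume worth counting

- north-east: at 8.0 d add free catalyst, 100 % of the amount charged, then wait 15 d
- east: at 8.0 d add partner, 50.0 % of the amount charged, then wait 15 d
- south-west: change nothing and wait 15 d more
- west: at 8.0 d take out 90 % of the product then present, then wait 15 d

1. product, in percent of the substrate first charged, at 8.0 d
2. which option adds most product ("none" when 2 percentage points or less is all one gets) (north-east / east / south-west / west / none)
3. product present, with what was taken out counted in, in percent of the substrate first charged, after north-east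
4. product present, with what was taken out counted in, in percent of the substrate first charged, after south-west

The midnight readings from 96.0 h to 144 h average 16.3 %, and this reckoning commits to that figure for the flask at 8.0 d. It reads the stall as one-to-one capture of free catalyst by impurity, with free catalyst the limiting reagent of that capture. On that reading, 9.09 % of the impurity charge stands over once each free catalyst has taken one impurity, and this share is the impurity surplus. In the flask, that remainder would cost a north-east dose a part of itself and leave 90.0 % of the dose free. At the same product per catalyst, the dose would add 15 percentage points, for a total of 30.9 %.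

The forecast gives 16.5 % now, 16.8 % after south-west, and north-east as the best option, reaching 92 %, where fresh catalyst “should nearly finish the substrate”. This reckoning holds 16.3 % for the figure now and 30.9 % against that last one.

The flask gives 16.5 % at 8.0 d and 16.7 % after south-west. North-east adds 6.3 points, more than any other option, and reaches 22.9 %.

    substrate + free catalyst ⇌ catalyst intermediate A (K = 16.0 M⁻¹, k = 10.0 M⁻¹ s⁻¹)
    catalyst intermediate A → catalyst intermediate B (k = 0.0310 s⁻¹)
    partner + catalyst intermediate B → catalyst intermediate C (k = 0.170 M⁻¹ s⁻¹)
    catalyst intermediate C → free catalyst + product (k = 0.00650 s⁻¹)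
    2 partner → homo dimer (k = 1.00 × 10⁻⁴ M⁻¹ s⁻¹)
    free catalyst → spent catalyst A (k = 8.40 × 10⁻⁸ s⁻¹)
    free catalyst + impurity → spent catalyst B (k = 6.20 M⁻¹ s⁻¹)

The figure that parts from both reckonings is 22.9 %. At 192 h, the flask holds 3.25 % of its partner free, with 88.5 % of the partner charge standing as homo dimer, and that free remainder equals 6.5 points of the substrate charge, against the 6.3 points gained. The impurity surplus of 9.09 % stands beside the 9.3 % of impurity found in the flask at that time.

In the neighbour flask charged with 3.7 × 10⁻⁴ M of impurity, the surplus gives 45.9 %. That flask keeps 46 % of its impurity and makes 5.75 % of product.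

(The data are calculated with constants of no real substance, and the scatter is random.)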